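The central quinone (ring A: C1 acetoxy, C2 aryl, C3 carbonyl, C4 hydroxy, C5 aryl, C6 carbonyl) alternates oxygen and aryl substituents and carries para oxygens at C3 and C6. That pattern is disconnected into three pieces: C6–C1–C2 from a chromium alkenyl(methoxy)carbene, C4–C5 from an aryl ynol ether and C3 from a carbonyl ligand. One benzannulation forms C5–C6, C3–C4 and C2–C3 and delivers ring A fully substituted as a 4-methoxyphenol. Its precursors are pentacarbonyl[1,2-dimethoxy-3-(4-benzyloxyphenyl)propenylidene]chromium and 1-(benzyloxy)-4-(ethoxyethynyl)benzene. Oxidation, hydrolysis, monoacetylation and debenzylation then complete the synthesis.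

Key step: step 4

Remark: apart from the acetyl group the target core is C2-symmetric, so acetylation of either quinone hydroxyl of the symmetric dihydroxyquinone 14 gives the same compound.

Step 1
Reactants: 1 tributyl(methoxymethyl)stannane; 2 chromium hexacarbonyl
Product: 5 pentacarbonyl(1,2-dimethoxyethylidene)chromium, via methoxymethyllithium 3 (not isolated), via lithium pentacarbonyl(methoxyacetyl)chromate 4 (not isolated)
Conditions: n-BuLi, THF, −78 °C; Cr(CO)6, THF, −78 °C to rt; Me3OBF4, CH2Cl2, 0 °C
Reagents that add atoms: trimethyloxonium tetrafluoroborate, C[O+](C)C.F[B-](F)(F)F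
Why: Tin–lithium exchange gives the α-alkoxy organolithium, which adds to a carbonyl ligand of Cr(CO)6 to give an acylchromate that the hard oxonium salt methylates on oxygen, the standard Fischer carbene synthesis; no stereocentre is formed.

Step 2
Reactants: 5 pentacarbonyl(1,2-dimethoxyethylidene)chromium; 6 4-(benzyloxy)benzaldehyde
Product: 7 pentacarbonyl{(2Z)-1,2-dimethoxy-3-[4-(benzyloxy)phenyl]prop-2-en-1-ylidene}chromium
Conditions: Et3N, Me3SiCl, Et2O, rt
Reagents that add atoms: none
Why: The CH2 group next to the carbene carbon is about as acidic as that of a 1,3-dicarbonyl compound, so an amine/silyl chloride-promoted aldol condensation of an alkyl(alkoxy)carbene complex with a non-enolisable aryl aldehyde should give the conjugated alkenyl complex, the elimination placing the bulky Cr(CO)5 carbene carbon trans to the aryl group, which is the (Z) descriptor because of the 2-methoxy group.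

Step 3
Reactants: 8 1-(benzyloxy)-4-iodobenzene; 9 ethoxyacetylene
Product: 10 1-(benzyloxy)-4-(ethoxyethynyl)benzene
Conditions: PdCl2(PPh3)2 (cat.), CuI (cat.), Et3N, THF, rt
Reagents that add atoms: none
Why: Sonogashira coupling of a terminal alkyne with an aryl iodide runs at room temperature under basic, non-aqueous conditions that the acid-sensitive ynol ether tolerates.

Step 4
Reactants: 7 pentacarbonyl{(2Z)-1,2-dimethoxy-3-[4-(benzyloxy)phenyl]prop-2-en-1-ylidene}chromium; 10 1-(benzyloxy)-4-(ethoxyethynyl)benzene
Product: 12 2-ethoxy-4,5-dimethoxy-3,6-bis[4-(benzyloxy)phenyl]phenol, via tricarbonyl(arene)chromium complex 11 (not isolated)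
Conditions: 10 (1.5 equiv), THF, 50 °C, Ar; then air, rt
Reagents that add atoms: none
Why: Proposed new method: thermal loss of one carbonyl ligand from 7 opens a site on chromium, the ynol ether 10 inserts with its nucleophilic aryl-bearing carbon bonding to the electrophilic carbene carbon (C5–C6), a carbonyl ligand then inserts into the new ethoxy-stabilised carbene (C3–C4) to give a dienylketene, and the ketene carbon closes onto the aryl-bearing vinyl carbon (C2–C3) before enolisation of the C2 hydrogen gives the phenol as its Cr(CO)3 complex 11, which air demetallates. The closest known reaction type is the Dötz benzannulation of alkenyl(alkoxy)carbene chromium complexes with alkyl- or aryl-substituted alkynes, for which oxygen-substituted alkynes are not an established partner. Ring A closes by a thermal disrotatory 6π-electrocyclisation of the chromium-bound dienylketene, and no stereocentre is formed. The step needs regioselective insertion, secured by the strong polarisation of the ynol ether that makes its aryl-bearing carbon the nucleophile, and six- over five-membered ring closure, favoured by the alkenyl (non-aromatic) carbene, the coordinating solvent and the carbonyl-rich pentacarbonyl complex. The (Z)-alkene of 7 turns the C2 hydrogen inward and the aryl group outward in the closing triene, so the cyclisation is not hindered.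

Step 5
Reactants: 12 2-ethoxy-4,5-dimethoxy-3,6-bis[4-(benzyloxy)phenyl]phenol
Product: 13 2-ethoxy-5-methoxy-3,6-bis[4-(benzyloxy)phenyl]cyclohexa-2,5-diene-1,4-dione
Conditions: (NH4)2Ce(NO3)6, MeCN/H2O, 0 °C
Reagents that add atoms: water, O
Why: Oxidative demethylation of a 4-methoxyphenol by tetravalent cerium: two one-electron oxidations give a phenoxonium ion, water adds at the methoxy-bearing C6 and methanol is lost to give the 1,4-quinone, while the benzyl, ethyl and remaining methyl ethers should not be touched in a short reaction at 0 °C.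

Step 6
Reactants: 13 2-ethoxy-5-methoxy-3,6-bis[4-(benzyloxy)phenyl]cyclohexa-2,5-diene-1,4-dione
Product: 14 2,5-dihydroxy-3,6-bis[4-(benzyloxy)phenyl]cyclohexa-2,5-diene-1,4-dione
Conditions: NaOH, THF/MeOH/H2O, 50 °C; then HCl (aq)
Reagents that add atoms: sodium hydroxide, [Na+].[OH-]
Why: Both alkoxy groups of 13 are vinylogous esters, so hydroxide replaces them by conjugate addition–elimination (vinylogous saponification), the resulting dianion resists further attack and acidification gives the dihydroxyquinone, with the benzyl aryl ethers inert to base.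

Step 7
Reactants: 14 2,5-dihydroxy-3,6-bis[4-(benzyloxy)phenyl]cyclohexa-2,5-diene-1,4-dione
Product: 15 2,5-bis[4-(benzyloxy)phenyl]-4-hydroxy-3,6-dioxocyclohexa-1,4-dien-1-yl acetate
Conditions: Ac2O (1.0 equiv), pyridine, CH2Cl2, 0 °C
Reagents that add atoms: acetic anhydride, CC(=O)OC(C)=O
Why: O-Acylation of a vinylogous acid with one equivalent of anhydride; the two hydroxyls of 14 are equivalent, and the first acetyl group lowers the nucleophilicity of the remaining vinylogous carboxylate, which should favour the monoacetate over the diacetate.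

Step 8
Reactants: 15 2,5-bis[4-(benzyloxy)phenyl]-4-hydroxy-3,6-dioxocyclohexa-1,4-dien-1-yl acetate
Product: 17 4-hydroxy-2,5-bis(4-hydroxyphenyl)-3,6-dioxocyclohexa-1,4-dien-1-yl acetate, via leuco hydroquinone acetate 16 (not isolated)
Conditions: H2 (1 atm), Pd/C, EtOAc, rt; then air, rt
Reagents that add atoms: none
Why: Catalytic hydrogenolysis of the two aryl benzyl ethers in a non-nucleophilic solvent also reduces the quinone to the hydroquinone 16, which air reoxidises on work-up; a shift of the acetyl group to the neighbouring hydroxyl in 16 would be degenerate, because reoxidation of either isomer gives the same quinone monoacetate.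

Compound list
1 | tributyl(methoxymethyl)stannane | CCCC[Sn](CCCC)(CCCC)COC | starting material
2 | chromium hexacarbonyl | O=C=[Cr](=C=O)(=C=O)(=C=O)(=C=O)=C=O | starting material
3 | methoxymethyllithium | [Li]COC | intermediate
4 | lithium pentacarbonyl(2-methoxy-1-oxidoethylidene)chromate, the acylchromate from addition of 3 to a carbonyl ligand of 2 | [Li+].COCC([O-])=[Cr](=C=O)(=C=O)(=C=O)(=C=O)=C=O | intermediate
5 | pentacarbonyl(1,2-dimethoxyethylidene)chromium | COCC(OC)=[Cr](=C=O)(=C=O)(=C=O)(=C=O)=C=O | intermediate
6 | 4-(benzyloxy)benzaldehyde | O=Cc1ccc(OCc2ccccc2)cc1 | starting material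
7 | pentacarbonyl{(2Z)-1,2-dimethoxy-3-[4-(benzyloxy)phenyl]prop-2-en-1-ylidene}chromium (carbene carbon trans to the aryl group) | COC(=[Cr](=C=O)(=C=O)(=C=O)(=C=O)=C=O)/C(OC)=C/c1ccc(OCc2ccccc2)cc1 | intermediate
8 | 1-(benzyloxy)-4-iodobenzene | Ic1ccc(OCc2ccccc2)cc1 | starting material
9 | ethoxyacetylene | CCOC#C | starting material
10 | 1-(benzyloxy)-4-(ethoxyethynyl)benzene | CCOC#Cc1ccc(OCc2ccccc2)cc1 | intermediate
11 | tricarbonyl{η6-2-ethoxy-4,5-dimethoxy-3,6-bis[4-(benzyloxy)phenyl]phenol}chromium, Cr(CO)3 bound to the central ring (the η6 bond is not drawn; the two parts are joined by a dot) | COc1c(OC)c(-c2ccc(OCc3ccccc3)cc2)c(O)c(OCC)c1-c1ccc(OCc2ccccc2)cc1.O=C=[Cr](=C=O)=C=O | intermediate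
12 | 2-ethoxy-4,5-dimethoxy-3,6-bis[4-(benzyloxy)phenyl]phenol | COc1c(OC)c(c2ccc(OCc3ccccc3)cc2)c(O)c(OCC)c1c1ccc(OCc2ccccc2)cc1 | intermediate
13 | 2-ethoxy-5-methoxy-3,6-bis[4-(benzyloxy)phenyl]cyclohexa-2,5-diene-1,4-dione | CCOC1=C(c2ccc(OCc3ccccc3)cc2)C(=O)C(OC)=C(c2ccc(OCc3ccccc3)cc2)C1=O | intermediate
14 | 2,5-dihydroxy-3,6-bis[4-(benzyloxy)phenyl]cyclohexa-2,5-diene-1,4-dione | OC1=C(c2ccc(OCc3ccccc3)cc2)C(=O)C(O)=C(c2ccc(OCc3ccccc3)cc2)C1=O | intermediate
15 | 2,5-bis[4-(benzyloxy)phenyl]-4-hydroxy-3,6-dioxocyclohexa-1,4-dien-1-yl acetate | CC(=O)OC1=C(c2ccc(OCc3ccccc3)cc2)C(=O)C(O)=C(c2ccc(OCc3ccccc3)cc2)C1=O | intermediate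
16 | 2,4,5-trihydroxy-3,6-bis(4-hydroxyphenyl)phenyl acetate | CC(=O)Oc1c(-c2ccc(O)cc2)c(O)c(O)c(-c2ccc(O)cc2)c1O | intermediate
17 | 4-hydroxy-2,5-bis(4-hydroxyphenyl)-3,6-dioxocyclohexa-1,4-dien-1-yl acetate | CC(=O)OC1=C(c2ccc(O)cc2)C(=O)C(O)=C(c2ccc(O)cc2)C1=O | target

Total steps: 8. Longest linear sequence: 7 steps (1, 2, 4, 5, 6, 7, 8); step 3 is the side branch.

Steps most likely to fail

Step 4 (Proposed new method). After alkyne insertion the ethoxy-stabilised carbene may resist carbonyl insertion and divert to five-membered ring closure, or stop as a stable insertion product. Insertion may also occur with the opposite orientation. The fallback uses known cross-coupling chemistry and sets out from 8. Miyaura borylation (B2pin2, PdCl2(dppf), KOAc, dioxane, 80 °C) should give 2-[4-(benzyloxy)phenyl]-4,4,5,5-tetramethyl-1,3,2-dioxaborolane F1. A twofold Suzuki–Miyaura coupling of F1 with the known reagent 2,5-dibromo-3,6-dimethoxycyclohexa-2,5-diene-1,4-dione (COC1=C(Br)C(=O)C(OC)=C(Br)C1=O; Pd(PPh3)4, K2CO3, dioxane/H2O, 80 °C) should give 2,5-bis[4-(benzyloxy)phenyl]-3,6-dimethoxycyclohexa-2,5-diene-1,4-dione F2. Hydrolysis of F2 under the conditions of step 6 comes back to the route at 14.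

Step 2. The hindered α-methoxy carbene carbanion may add too slowly to the aldehyde, or the adduct may revert or decompose before elimination. The fallback sets out from 6 and 2 and installs the carbene carbon last instead of the alkene. Condensation of 6 with methyl methoxyacetate (NaOMe, MeOH) should give methyl (2Z)-3-[4-(benzyloxy)phenyl]-2-methoxyprop-2-enoate F3. Saponification (LiOH, THF/H2O) gives (2Z)-3-[4-(benzyloxy)phenyl]-2-methoxyprop-2-enoic acid F4, and oxalyl chloride with catalytic DMF gives (2Z)-3-[4-(benzyloxy)phenyl]-2-methoxyprop-2-enoyl chloride F5. Reduction of 2 with KC8 in THF at −78 °C gives dipotassium pentacarbonylchromate F6, which F5 acylates to potassium pentacarbonyl{(2Z)-3-[4-(benzyloxy)phenyl]-2-methoxy-1-oxidoprop-2-en-1-ylidene}chromate F7. O-Methylation with Me3OBF4 comes back to the route at 7. Acylation of the pentacarbonylchromate dianion by an acid chloride followed by O-alkylation is an established alternative to the organolithium route to alkoxycarbene complexes.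

Step 7. Over-acetylation to the diacetate, together with incomplete conversion, may leave little monoacetate, because the substrate is symmetric. The fallback sets out from 14 and works subtractively. Exhaustive acetylation (excess Ac2O, pyridine, DMAP cat.) gives 2,5-bis[4-(benzyloxy)phenyl]-3,6-dioxocyclohexa-1,4-diene-1,4-diyl diacetate F8. One equivalent of LiOH in THF/H2O at 0 °C then removes a single acetyl group and comes back to the route at 15. The first cleavage leaves a vinylogous carboxylate anion that deactivates the second ester, and hydroxide attack at either the acetyl carbonyl or the ring carbon leads to the same product.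

Further compounds
F1 | step 4 | 2-[4-(benzyloxy)phenyl]-4,4,5,5-tetramethyl-1,3,2-dioxaborolane | CC1(C)OB(OC1(C)C)c1ccc(OCc2ccccc2)cc1
F2 | step 4 | 2,5-bis[4-(benzyloxy)phenyl]-3,6-dimethoxycyclohexa-2,5-diene-1,4-dione | COC1=C(c2ccc(OCc3ccccc3)cc2)C(=O)C(OC)=C(c2ccc(OCc3ccccc3)cc2)C1=O
F3 | step 2 | methyl (2Z)-3-[4-(benzyloxy)phenyl]-2-methoxyprop-2-enoate | COC(=O)/C(OC)=C/c1ccc(OCc2ccccc2)cc1
F4 | step 2 | (2Z)-3-[4-(benzyloxy)phenyl]-2-methoxyprop-2-enoic acid | OC(=O)/C(OC)=C/c1ccc(OCc2ccccc2)cc1
F5 | step 2 | (2Z)-3-[4-(benzyloxy)phenyl]-2-methoxyprop-2-enoyl chloride | ClC(=O)/C(OC)=C/c1ccc(OCc2ccccc2)cc1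
F6 | step 2 | dipotassium pentacarbonylchromate | [K+].[K+].O=C=[Cr-2](=C=O)(=C=O)(=C=O)=C=O
F7 | step 2 | potassium pentacarbonyl{(2Z)-3-[4-(benzyloxy)phenyl]-2-methoxy-1-oxidoprop-2-en-1-ylidene}chromate | [K+].[O-]C(=[Cr](=C=O)(=C=O)(=C=O)(=C=O)=C=O)/C(OC)=C/c1ccc(OCc2ccccc2)cc1
F8 | step 7 | 2,5-bis[4-(benzyloxy)phenyl]-3,6-dioxocyclohexa-1,4-diene-1,4-diyl diacetate | CC(=O)OC1=C(c2ccc(OCc3ccccc3)cc2)C(=O)C(OC(C)=O)=C(c2ccc(OCc3ccccc3)cc2)C1=O
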